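**Strategy.** The ε-ring (C1'–C6') is disconnected between the gem-dimethyl carbon C1' and the methylene C2'. With C3' as a ketone, C2' is an α'-enolate carbon and C1' the δ-terminus of the dienone C3'(=O)–C4'=C5'–C6'=C1'. One base-mediated operation opens a 2H-pyran to its (Z)-dienone, joins C2' to C1' by vinylogous Michael (anionic 6π) ring closure and expels a pivalate from C7', giving achiral 4-methylene-isophorone. Transfer hydrogenation then sets C3' and hydroboration relays it to C6'. The resulting ε-C15 phosphonium salt, the C10 dialdehyde and an acetylenic C15 salt made from actinol by Sonogashira coupling are united by two Wittig reactions.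

Key step: step 4

Remarks on the chemistry:
- Locants are carotenoid locants, unprimed for the acetylenic β-half and primed for the ε-half. The target is (all-E)-(3R,3'R,6'R)-7,8-didehydro-β,ε-carotene-3,3'-diol, with 3'-OH and the C6' chain trans.
- Assumption: (Z)-dienones 6 and 9 rest mainly as their 2H-pyran valence tautomers 7 and 8, with which they equilibrate quickly at room temperature by oxa-6π electrocyclization. The chemistry is unchanged if the open forms predominate.
- Assumption: (4R,6R)-actinol (24), the C10 dialdehyde (32), enynol 28 and phosphonate 18 are purchased.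

**Route**

Step 1
Reactants: 1 acetylacetone
Product: 2 (2Z)-4-oxopent-2-en-2-yl trifluoromethanesulfonate
Conditions: Tf2O, aq. LiOH, toluene, 0–5 °C
Reagents that add atoms: trifluoromethanesulfonic anhydride, O=S(=O)(OS(=O)(=O)C(F)(F)F)C(F)(F)F
Why: O-sulfonylation of the chelated lithium (Z)-enolate of the 1,3-diketone (enol triflate formation) should fix the triflyloxy group cis to the acetyl group, the geometry that later places C3' and C6' cis on C4'=C5'.

Step 2
Reactants: 3 but-2-yn-1-ol; 2 (2Z)-4-oxopent-2-en-2-yl trifluoromethanesulfonate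
Product: 7 (2,2,4,6-tetramethyl-2H-pyran-3-yl)methanol, via alkenylmagnesium alkoxide 4 (not isolated), via alkenylzinc alkoxide 5 (not isolated), via open-chain Z-hydroxydienone 6 (not isolated)
Conditions: MeMgBr (2.5 equiv), Fe(acac)3 (10 mol %), THF, −78 → 0 °C; ZnCl2, 0 °C; then 2 (1.3 equiv), Pd(OAc)2 (5 mol %), SPhos (10 mol %), 23 → 45 °C; aq. NH4Cl
Reagents that add atoms: methylmagnesium bromide, C[Mg]Br
Why: Alkoxide-directed iron-catalysed carbomagnesiation should put the methyl on the distal alkyne carbon (the future C1', whose two methyls make the addition geometry irrelevant) and the metal on C6', after which transmetalation to zinc and Negishi coupling with retention at the enol triflate give the (Z)-dienone that closes to the 2H-pyran by oxa-6π electrocyclization.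

Step 3
Reactants: 7 (2,2,4,6-tetramethyl-2H-pyran-3-yl)methanol
Product: 8 (2,2,4,6-tetramethyl-2H-pyran-3-yl)methyl 2,2-dimethylpropanoate
Conditions: PivCl, pyridine, DMAP (cat.), CH2Cl2, 0 → 23 °C
Reagents that add atoms: pivaloyl chloride, CC(C)(C)C(Cl)=O
Why: DMAP-catalysed acylation of the primary alcohol installs at C7' a leaving group without α-hydrogens that resists direct SN2 displacement but is adequate for E1cB loss.

Step 4
Reactants: 8 (2,2,4,6-tetramethyl-2H-pyran-3-yl)methyl 2,2-dimethylpropanoate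
Product: 12 3,5,5-trimethyl-4-methylidenecyclohex-2-en-1-one, via open-chain Z-dienone pivalate 9 (not isolated), via potassium trienolate 10 (not isolated), via cyclic potassium dienolate 11 (not isolated)
Conditions: KOt-Bu (1.1 equiv), THF (0.05 M), 0 → 23 °C
Reagents that add atoms: none
Why: Retro-oxa-6π opening of pyran 8 releases (Z)-dienone 9, whose methyl ketone is converted (under alkoxide equilibration) into the cross-conjugated α'-trienolate 10; C2' then adds to C1', the δ-carbon of its own dienone (intramolecular vinylogous Michael addition, equivalently an oxyanion-accelerated disrotatory 6π-electrocyclization of a 2-oxidohexatriene), and dienolate 11 expels pivalate from C7' by vinylogous E1cB, so the net change is an intramolecular SN2' alkylation. The closest known reaction is the base-mediated closure of (Z)-4,6-dimethylhepta-3,5-dien-2-one to isophorone, which forms the same CH2–CMe2 bond. The six-membered carbocycle is closed in a 6-endo-trig (6π) mode. No stereocentre is formed, since C1' carries two methyls and C2' two hydrogens, and product 12 is achiral by design so that configuration can be introduced afterwards under catalyst control. The step needs C- rather than O-attack and attack at C1' rather than direct displacement at C7': only C-attack leads to a carbonyl-stabilised dienolate, a carboxylate is a poor nucleofuge for direct SN2 yet sufficient for E1cB, and the Z geometry of C4'=C5' is secured by the pyran–dienone valence tautomerism.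

Step 5
Reactants: 12 3,5,5-trimethyl-4-methylidenecyclohex-2-en-1-one
Product: 13 (1R)-3,5,5-trimethyl-4-methylidenecyclohex-2-en-1-ol
Conditions: RuCl[(R,R)-TsDPEN](p-cymene) (1 mol %), HCO2Na, H2O/EtOAc, 40 °C
Reagents that add atoms: none
Why: Noyori–Ikariya asymmetric transfer hydrogenation should reduce the C3' carbonyl 1,2-selectively, the dienyl π-system taking the place of the aryl group in the catalyst's CH/π recognition so that hydride reaches the Si face and sets C3' as R, as in the known reduction of the same carbonyl of ketoisophorone.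

Step 6
Reactants: 13 (1R)-3,5,5-trimethyl-4-methylidenecyclohex-2-en-1-ol
Product: 14 tert-butyldimethyl{[(1R)-3,5,5-trimethyl-4-methylidenecyclohex-2-en-1-yl]oxy}silane
Conditions: TBSCl, imidazole, DMF, 23 °C
Reagents that add atoms: tert-butyldimethylsilyl chloride, CC(C)(C)[Si](C)(C)Cl
Why: Standard silylation protects the dienylic alcohol under non-acidic conditions and supplies the bulky pseudo-equatorial group used for conformational control in the next step.

Step 7
Reactants: 14 tert-butyldimethyl{[(1R)-3,5,5-trimethyl-4-methylidenecyclohex-2-en-1-yl]oxy}silane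
Product: 16 [(1R,4R)-4-(tert-butyldimethylsilyloxy)-2,6,6-trimethylcyclohex-2-en-1-yl]methanol, via B-alkyl-9-BBN adduct 15 (not isolated)
Conditions: 9-BBN, THF, 0 → 23 °C; then NaOH, H2O2, 0 °C
Reagents that add atoms: hydrogen peroxide, OO
Why: Hydroboration–oxidation with 9-BBN should engage only the exocyclic 1,1-disubstituted alkene (boron on C7') and deliver hydrogen to C6' anti to the pseudo-axial C1' methyl of the half-chair that keeps the C3' silyloxy group pseudo-equatorial, that is syn to the silyloxy group, which sets C6' as R with CH2OH trans to the C3' oxygen.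

Step 8
Reactants: 16 [(1R,4R)-4-(tert-butyldimethylsilyloxy)-2,6,6-trimethylcyclohex-2-en-1-yl]methanol
Product: 17 (1R,4R)-4-(tert-butyldimethylsilyloxy)-2,6,6-trimethylcyclohex-2-ene-1-carbaldehyde
Conditions: Dess–Martin periodinane, NaHCO3, CH2Cl2, 0 → 23 °C
Reagents that add atoms: none
Why: Buffered Dess–Martin oxidation is neutral, so the α-stereocentre C6' and the β,γ-position of the C4'=C5' alkene should be retained.

Step 9
Reactants: 17 (1R,4R)-4-(tert-butyldimethylsilyloxy)-2,6,6-trimethylcyclohex-2-ene-1-carbaldehyde; 18 ethyl (2E)-4-(diethoxyphosphoryl)-3-methylbut-2-enoate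
Product: 20 ethyl (2E,4E)-5-[(1R,4R)-4-(tert-butyldimethylsilyloxy)-2,6,6-trimethylcyclohex-2-en-1-yl]-3-methylpenta-2,4-dienoate, via lithiated phosphonate 19 (not isolated)
Conditions: 18, LiHMDS, THF, −78 °C; then 17, −78 → 0 °C
Reagents that add atoms: none
Why: Horner–Wadsworth–Emmons olefination with the preformed stabilised anion should form C7'=C8' with E geometry and add to the aldehyde faster than it deprotonates the hindered C6'–H, any minor (2Z) isomer being removed by chromatography.

Step 10
Reactants: 20 ethyl (2E,4E)-5-[(1R,4R)-4-(tert-butyldimethylsilyloxy)-2,6,6-trimethylcyclohex-2-en-1-yl]-3-methylpenta-2,4-dienoate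
Product: 21 (2E,4E)-5-[(1R,4R)-4-(tert-butyldimethylsilyloxy)-2,6,6-trimethylcyclohex-2-en-1-yl]-3-methylpenta-2,4-dien-1-ol
Conditions: DIBAL-H (2.2 equiv), CH2Cl2, −78 °C; Rochelle salt
Reagents that add atoms: none
Why: 1,2-Reduction of the dienoate by DIBAL-H gives the allylic alcohol without touching the alkenes or the silyl ether.

Step 11
Reactants: 21 (2E,4E)-5-[(1R,4R)-4-(tert-butyldimethylsilyloxy)-2,6,6-trimethylcyclohex-2-en-1-yl]-3-methylpenta-2,4-dien-1-ol
Product: 23 {(2E,4E)-5-[(1R,4R)-4-(tert-butyldimethylsilyloxy)-2,6,6-trimethylcyclohex-2-en-1-yl]-3-methylpenta-2,4-dien-1-yl}triphenylphosphonium bromide, via allylic bromide 22 (not isolated)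
Conditions: PPh3 (2.5 equiv), CBr4 (1.2 equiv), 2,6-lutidine, CH2Cl2, 0 → 23 °C
Reagents that add atoms: triphenylphosphine, c1ccc(cc1)P(c1ccccc1)c1ccccc1; carbon tetrabromide, BrC(Br)(Br)Br
Why: Appel bromination followed by in situ SN2 quaternisation with the excess phosphine makes the Wittig salt under neutral conditions, which spares the acid-labile allylic C3' silyl ether.

Step 12
Reactants: 24 (4R,6R)-4-hydroxy-2,2,6-trimethylcyclohexan-1-one (actinol)
Product: 25 (4R,6R)-4-(tert-butyldimethylsilyloxy)-2,2,6-trimethylcyclohexan-1-one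
Conditions: TBSCl, imidazole, DMF, 23 °C
Reagents that add atoms: tert-butyldimethylsilyl chloride, CC(C)(C)[Si](C)(C)Cl
Why: Silylation protects the chiral-pool carbinol that becomes C3 (R).

Step 13
Reactants: 25 (4R,6R)-4-(tert-butyldimethylsilyloxy)-2,2,6-trimethylcyclohexan-1-one
Product: 27 (4R)-4-(tert-butyldimethylsilyloxy)-2,6,6-trimethylcyclohex-1-en-1-yl trifluoromethanesulfonate, via potassium enolate 26 (not isolated)
Conditions: KHMDS, THF, −78 → 0 °C; then PhNTf2, −78 → 23 °C
Reagents that add atoms: N-phenylbis(trifluoromethanesulfonimide), O=S(=O)(N(c1ccccc1)S(=O)(=O)C(F)(F)F)C(F)(F)F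
Why: The ketone has a single enolisable position because the other α-carbon is quaternary, so enol triflate formation is regiochemically unambiguous and gives the C5=C6 alkene.

Step 14
Reactants: 27 (4R)-4-(tert-butyldimethylsilyloxy)-2,6,6-trimethylcyclohex-1-en-1-yl trifluoromethanesulfonate; 28 (2E)-3-methylpent-2-en-4-yn-1-ol
Product: 29 (2E)-5-[(4R)-4-(tert-butyldimethylsilyloxy)-2,6,6-trimethylcyclohex-1-en-1-yl]-3-methylpent-2-en-4-yn-1-ol
Conditions: Pd(PPh3)4 (5 mol %), CuI (10 mol %), i-Pr2NH, DMF, 23 → 50 °C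
Reagents that add atoms: none
Why: Sonogashira coupling forms the C6–C7 bond and carries the preset (E)-C9=C10 geometry of the enynol through unchanged.

Step 15
Reactants: 29 (2E)-5-[(4R)-4-(tert-butyldimethylsilyloxy)-2,6,6-trimethylcyclohex-1-en-1-yl]-3-methylpent-2-en-4-yn-1-ol
Product: 31 {(2E)-5-[(4R)-4-(tert-butyldimethylsilyloxy)-2,6,6-trimethylcyclohex-1-en-1-yl]-3-methylpent-2-en-4-yn-1-yl}triphenylphosphonium bromide, via allylic bromide 30 (not isolated)
Conditions: PPh3 (2.5 equiv), CBr4 (1.2 equiv), 2,6-lutidine, CH2Cl2, 0 → 23 °C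
Reagents that add atoms: triphenylphosphine, c1ccc(cc1)P(c1ccccc1)c1ccccc1; carbon tetrabromide, BrC(Br)(Br)Br
Why: Appel bromination and in situ quaternisation give the acetylenic C15 Wittig salt with the silyl ether intact.

Step 16
Reactants: 31 acetylenic C15 phosphonium bromide; 32 (2E,4E,6E)-2,7-dimethylocta-2,4,6-trienedial
Product: 34 (2E,4E,6E,8E,10E)-13-[(4R)-4-(tert-butyldimethylsilyloxy)-2,6,6-trimethylcyclohex-1-en-1-yl]-2,7,11-trimethyltrideca-2,4,6,8,10-pentaen-12-ynal, via phosphorus ylide 33 (not isolated)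
Conditions: 31, NaHMDS, THF, −78 °C; added to 32 (3 equiv), −78 → 0 °C; then n-heptane, 80 °C
Reagents that add atoms: none
Why: Wittig olefination by inverse addition to excess dialdehyde should give mono-condensation at C11=C12 (the product aldehyde is less electrophilic), and brief heating should convert the hindered (11Z) by-product into the E isomer.

Step 17
Reactants: 23 ε-C15 phosphonium bromide; 34 C25 acetylenic aldehyde
Product: 36 (3R,3'R,6'R)-3,3'-bis(tert-butyldimethylsilyloxy)-7,8-didehydro-β,ε-carotene, via phosphorus ylide 35 (not isolated)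
Conditions: 23, NaHMDS, THF, −78 °C; then 34, −78 → 23 °C; then n-heptane, 80 °C
Reagents that add atoms: none
Why: The second Wittig olefination forms C11'=C12' and completes the C40 skeleton, with thermal Z→E isomerisation of the new disubstituted bond and no stereocentre affected.

Step 18
Reactants: 36 (3R,3'R,6'R)-3,3'-bis(tert-butyldimethylsilyloxy)-7,8-didehydro-β,ε-carotene
Product: 37 (all-E)-(3R,3'R,6'R)-7,8-didehydro-β,ε-carotene-3,3'-diol
Conditions: TBAF, THF, 0 → 23 °C, dark, argon
Reagents that add atoms: none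
Why: Fluoride desilylation removes both silyl ethers under non-acidic conditions, which avoids ionisation of the allylic 3'-alcohol.

**Compound list**

1 | acetylacetone (pentane-2,4-dione) | CC(=O)CC(C)=O | starting material
2 | (2Z)-4-oxopent-2-en-2-yl trifluoromethanesulfonate | CC(=O)/C=C(C)\OS(=O)(=O)C(F)(F)F | intermediate
3 | but-2-yn-1-ol | CC#CCO | starting material
4 | bromomagnesium 2-(bromomagnesio)-3-methylbut-2-en-1-olate (formed in situ) | CC(C)=C([Mg]Br)CO[Mg]Br | intermediate
5 | bromomagnesium 2-(chlorozincio)-3-methylbut-2-en-1-olate (formed in situ) | CC(C)=C([Zn]Cl)CO[Mg]Br | intermediate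
6 | (3Z)-5-(hydroxymethyl)-4,6-dimethylhepta-3,5-dien-2-one (open-chain tautomer of 7) | CC(=O)/C=C(C)\C(CO)=C(C)C | intermediate
7 | (2,2,4,6-tetramethyl-2H-pyran-3-yl)methanol | CC1=CC(C)=C(CO)C(C)(C)O1 | intermediate
8 | (2,2,4,6-tetramethyl-2H-pyran-3-yl)methyl 2,2-dimethylpropanoate | CC1=CC(C)=C(COC(=O)C(C)(C)C)C(C)(C)O1 | intermediate
9 | (3Z)-3-methyl-5-oxo-2-(propan-2-ylidene)hex-3-en-1-yl 2,2-dimethylpropanoate (open-chain tautomer of 8) | CC(=O)/C=C(C)\C(COC(=O)C(C)(C)C)=C(C)C | intermediate
10 | potassium α'-trienolate of 9 (formed in situ) | C=C([O-])/C=C(C)\C(COC(=O)C(C)(C)C)=C(C)C.[K+] | intermediate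
11 | potassium 3,5,5-trimethyl-4-(pivaloyloxymethyl)cyclohexa-1,3-dien-1-olate (formed in situ) | [K+].[O-]C1=CC(C)=C(COC(=O)C(C)(C)C)C(C)(C)C1 | intermediate
12 | 3,5,5-trimethyl-4-methylidenecyclohex-2-en-1-one | CC1=CC(=O)CC(C)(C)C1=C | intermediate
13 | (1R)-3,5,5-trimethyl-4-methylidenecyclohex-2-en-1-ol | CC1=C[C@H](O)CC(C)(C)C1=C | intermediate
14 | tert-butyldimethyl{[(1R)-3,5,5-trimethyl-4-methylidenecyclohex-2-en-1-yl]oxy}silane | CC1=C[C@H](O[Si](C)(C)C(C)(C)C)CC(C)(C)C1=C | intermediate
15 | B-alkyl-9-BBN adduct of 14 (boron on C7', formed in situ) | CC1=C[C@H](O[Si](C)(C)C(C)(C)C)CC(C)(C)[C@H]1CB1C2CCCC1CCC2 | intermediate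
16 | [(1R,4R)-4-(tert-butyldimethylsilyloxy)-2,6,6-trimethylcyclohex-2-en-1-yl]methanol | CC1=C[C@H](O[Si](C)(C)C(C)(C)C)CC(C)(C)[C@H]1CO | intermediate
17 | (1R,4R)-4-(tert-butyldimethylsilyloxy)-2,6,6-trimethylcyclohex-2-ene-1-carbaldehyde | CC1=C[C@H](O[Si](C)(C)C(C)(C)C)CC(C)(C)[C@H]1C=O | intermediate
18 | ethyl (2E)-4-(diethoxyphosphoryl)-3-methylbut-2-enoate | CCOC(=O)/C=C(\C)CP(=O)(OCC)OCC | starting material
19 | lithiated phosphonate 18 (formed in situ) | [Li+].CCOC(=O)/C=C(\C)[CH-]P(=O)(OCC)OCC | intermediate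
20 | ethyl (2E,4E)-5-[(1R,4R)-4-(tert-butyldimethylsilyloxy)-2,6,6-trimethylcyclohex-2-en-1-yl]-3-methylpenta-2,4-dienoate | CC1=C[C@H](O[Si](C)(C)C(C)(C)C)CC(C)(C)[C@H]1/C=C/C(C)=C/C(=O)OCC | intermediate
21 | (2E,4E)-5-[(1R,4R)-4-(tert-butyldimethylsilyloxy)-2,6,6-trimethylcyclohex-2-en-1-yl]-3-methylpenta-2,4-dien-1-ol | CC1=C[C@H](O[Si](C)(C)C(C)(C)C)CC(C)(C)[C@H]1/C=C/C(C)=C/CO | intermediate
22 | allylic bromide from 21 (formed in situ) | CC1=C[C@H](O[Si](C)(C)C(C)(C)C)CC(C)(C)[C@H]1/C=C/C(C)=C/CBr | intermediate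
23 | {(2E,4E)-5-[(1R,4R)-4-(tert-butyldimethylsilyloxy)-2,6,6-trimethylcyclohex-2-en-1-yl]-3-methylpenta-2,4-dien-1-yl}triphenylphosphonium bromide | CC1=C[C@H](O[Si](C)(C)C(C)(C)C)CC(C)(C)[C@H]1/C=C/C(C)=C/C[P+](c1ccccc1)(c1ccccc1)c1ccccc1.[Br-] | intermediate
24 | (4R,6R)-4-hydroxy-2,2,6-trimethylcyclohexan-1-one (actinol) | O=C1[C@H](C)C[C@@H](O)CC1(C)C | starting material
25 | (4R,6R)-4-(tert-butyldimethylsilyloxy)-2,2,6-trimethylcyclohexan-1-one | O=C1[C@H](C)C[C@@H](O[Si](C)(C)C(C)(C)C)CC1(C)C | intermediate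
26 | potassium enolate of 25 (formed in situ) | [K+].[O-]C1=C(C)C[C@@H](O[Si](C)(C)C(C)(C)C)CC1(C)C | intermediate
27 | (4R)-4-(tert-butyldimethylsilyloxy)-2,6,6-trimethylcyclohex-1-en-1-yl trifluoromethanesulfonate | O=S(=O)(OC1=C(C)C[C@@H](O[Si](C)(C)C(C)(C)C)CC1(C)C)C(F)(F)F | intermediate
28 | (2E)-3-methylpent-2-en-4-yn-1-ol | OC/C=C(\C)C#C | starting material
29 | (2E)-5-[(4R)-4-(tert-butyldimethylsilyloxy)-2,6,6-trimethylcyclohex-1-en-1-yl]-3-methylpent-2-en-4-yn-1-ol | OC/C=C(\C)C#CC1=C(C)C[C@@H](O[Si](C)(C)C(C)(C)C)CC1(C)C | intermediate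
30 | allylic bromide from 29 (formed in situ) | BrC/C=C(\C)C#CC1=C(C)C[C@@H](O[Si](C)(C)C(C)(C)C)CC1(C)C | intermediate
31 | {(2E)-5-[(4R)-4-(tert-butyldimethylsilyloxy)-2,6,6-trimethylcyclohex-1-en-1-yl]-3-methylpent-2-en-4-yn-1-yl}triphenylphosphonium bromide | [Br-].c1ccccc1[P+](c1ccccc1)(c1ccccc1)C/C=C(\C)C#CC1=C(C)C[C@@H](O[Si](C)(C)C(C)(C)C)CC1(C)C | intermediate
32 | (2E,4E,6E)-2,7-dimethylocta-2,4,6-trienedial | O=C/C(C)=C/C=C/C=C(C)/C=O | starting material
33 | phosphorus ylide from 31 (formed in situ) | c1ccccc1P(c1ccccc1)(c1ccccc1)=C/C=C(\C)C#CC1=C(C)C[C@@H](O[Si](C)(C)C(C)(C)C)CC1(C)C | intermediate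
34 | (2E,4E,6E,8E,10E)-13-[(4R)-4-(tert-butyldimethylsilyloxy)-2,6,6-trimethylcyclohex-1-en-1-yl]-2,7,11-trimethyltrideca-2,4,6,8,10-pentaen-12-ynal | O=C/C(C)=C/C=C/C=C(C)/C=C/C=C(\C)C#CC1=C(C)C[C@@H](O[Si](C)(C)C(C)(C)C)CC1(C)C | intermediate
35 | phosphorus ylide from 23 (formed in situ) | CC1=C[C@H](O[Si](C)(C)C(C)(C)C)CC(C)(C)[C@H]1/C=C/C(C)=C/C=P(c1ccccc1)(c1ccccc1)c1ccccc1 | intermediate
36 | (3R,3'R,6'R)-3,3'-bis(tert-butyldimethylsilyloxy)-7,8-didehydro-β,ε-carotene | CC1=C[C@H](O[Si](C)(C)C(C)(C)C)CC(C)(C)[C@H]1/C=C/C(C)=C/C=C/C(C)=C/C=C/C=C(C)/C=C/C=C(\C)C#CC1=C(C)C[C@@H](O[Si](C)(C)C(C)(C)C)CC1(C)C | intermediate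
37 | (all-E)-(3R,3'R,6'R)-7,8-didehydro-β,ε-carotene-3,3'-diol | CC1=C[C@H](O)CC(C)(C)[C@H]1/C=C/C(C)=C/C=C/C(C)=C/C=C/C=C(C)/C=C/C=C(\C)C#CC1=C(C)C[C@@H](O)CC1(C)C | target

**Step count:** 18 steps in total. The longest linear sequence is 13 steps (steps 1–11, 17, 18).

**Steps most likely to fail**

1. Step 4. The trienolate may be diverted into direct displacement at C7' or O-alkylation, and the cross-conjugated dienone product may oligomerise by Michael addition while base is present. Fallback from 8: silylate the open-chain tautomer (TMSOTf, Et3N, CH2Cl2) to the open-chain trimethylsilyl trienol ether F1. Heat it in toluene (about 90 °C) so that a neutral thermal disrotatory 6π-electrocyclization forms the same C1'–C2' bond and gives the cyclic silyl dienol ether F2. Treat F2 with TBAF at 0 °C so that the liberated dienolate loses pivalate, which returns to the route at 12 without any strong base in contact with the product.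

2. Step 7. Facial selectivity of hydrogen delivery to C6' rests on a conformational preference and may be insufficient, giving a mixture of C6' epimers. Fallback from 13: convert the free alcohol with Ph2PCl/Et3N into the diphenylphosphinite F3. Carry out a phosphinite-directed rhodium-catalysed hydroboration (RhCl(PPh3)3, catecholborane), which delivers B–H from the face of the C3' oxygen, and work up oxidatively (NaOH/H2O2) to the diol F4. Silylate both hydroxyls (TBSCl, imidazole) to the bis-silyl ether F5 and cleave the primary silyl ether selectively (PPTS, MeOH, 0 °C), which returns to the route at 16.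

3. Step 2. Transmetalation and reductive elimination between two hindered alkenyl partners may be slow, and residual methylzinc consumes the triflate. Fallback from 3: quench the iron-catalysed methylmagnesiation with iodine and isolate 2-iodo-3-methylbut-2-en-1-ol F6. Separately convert 2 with hexabutylditin, Pd(PPh3)4 and LiCl into (3Z)-4-(tributylstannyl)pent-3-en-2-one F7. Join F6 and F7 by a copper-assisted Stille coupling (Pd(PPh3)4, CuI, DMF) with retention of the Z geometry, which returns to the route at 7.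

Further compounds
F1 | step 4 | (3Z)-3-methyl-2-(propan-2-ylidene)-5-(trimethylsilyloxy)hexa-3,5-dien-1-yl 2,2-dimethylpropanoate | C=C(O[Si](C)(C)C)/C=C(C)\C(COC(=O)C(C)(C)C)=C(C)C
F2 | step 4 | [2,6,6-trimethyl-4-(trimethylsilyloxy)cyclohexa-1,3-dien-1-yl]methyl 2,2-dimethylpropanoate | C[Si](C)(C)OC1=CC(C)=C(COC(=O)C(C)(C)C)C(C)(C)C1
F3 | step 7 | (1R)-3,5,5-trimethyl-4-methylidenecyclohex-2-en-1-yl diphenylphosphinite | CC1=C[C@H](OP(c2ccccc2)c2ccccc2)CC(C)(C)C1=C
F4 | step 7 | (1R,4R)-4-(hydroxymethyl)-3,5,5-trimethylcyclohex-2-en-1-ol | CC1=C[C@H](O)CC(C)(C)[C@H]1CO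
F5 | step 7 | bis(tert-butyldimethylsilyl) ether of F4 | CC1=C[C@H](O[Si](C)(C)C(C)(C)C)CC(C)(C)[C@H]1CO[Si](C)(C)C(C)(C)C
F6 | step 2 | 2-iodo-3-methylbut-2-en-1-ol | CC(C)=C(I)CO
F7 | step 2 | (3Z)-4-(tributylstannyl)pent-3-en-2-one | CC(=O)/C=C(C)\[Sn](CCCC)(CCCC)CCCC
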